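**Plan**

1. Retrosynthesis cuts, in order: the two MOM acetals on O-5 and O-7; then, in one event, the C-3–C-1′ bond and the O-1–C-2 bond of ring C; then the two C-prenyl bonds of ring A and the pyran ring of the chromene.
2. Enabling feature: on ring B the free OH at C-4′ is para to C-1′, so ring B can be written as a 4-diazocyclohexa-2,5-dienone with N2 on C-1′ (a quinoid carbene precursor). C-3 is the nucleophilic α-carbon of a vinylogous amide whose β-carbon becomes C-2 and whose ortho-OH becomes O-1.
3. Forward: ring A is dressed first (C-diprenylation, MOM, enaminone). The 2,2-dimethylpyran ring is made by Knoevenagel/oxa-6π closure on cyclohexane-1,3-dione; its carbocycle is then aromatized to ring B, oxidized at the para position and turned into the diazide.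
4. The halves are joined by rhodium-carbene arylation of the enaminone α-C–H, with ring C closing in the same flask; acid removes the MOM groups last.
5. Stereochemistry: the target has no stereocentre; the cis alkene of the chromene is fixed by its ring.

Key step: step 8

Remark on the chemistry: the two ortho-OH groups of 3 are equivalent, so bis-protection is assumed to leave either one free and chelated to the ketone. Compounds 9 and 10 are racemic/stereoisomer mixtures and the C=N and C=C geometries of 13 and 15 are not controlled; all of this is erased in the next event.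

**Step 1**
Reactants: 1 2,4,6-trihydroxyacetophenone; 2 prenyl bromide
Product: 3 1-[2,4,6-trihydroxy-3,5-bis(3-methylbut-2-en-1-yl)phenyl]ethan-1-one
Conditions: 2 (2.1 equiv), 10% aq KOH, 0 °C to rt
Reagents that add atoms: none
Why: In water the phloroglucinol-type phenolate is alkylated at carbon rather than oxygen (nuclear C-prenylation of an acylphloroglucinol), the two free ring positions are the only aromatic C–H sites, and stoichiometry and low temperature hold back geminal over-alkylation.

**Step 2**
Reactants: 3 1-[2,4,6-trihydroxy-3,5-bis(3-methylbut-2-en-1-yl)phenyl]ethan-1-one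
Product: 4 1-[2-hydroxy-4,6-bis(methoxymethoxy)-3,5-bis(3-methylbut-2-en-1-yl)phenyl]ethan-1-one
Conditions: MOMCl (2.2 equiv), iPr2NEt, CH2Cl2, 0 °C to rt
Reagents that add atoms: chloromethyl methyl ether (MOMCl), COCCl
Why: MOM ether formation (O-alkylation) takes the para-OH and one ortho-OH, while the remaining ortho-OH is chelated to the ketone and should stay free to become O-1 later.

**Step 3**
Reactants: 4 1-[2-hydroxy-4,6-bis(methoxymethoxy)-3,5-bis(3-methylbut-2-en-1-yl)phenyl]ethan-1-one
Product: 5 (E)-3-(dimethylamino)-1-[2-hydroxy-4,6-bis(methoxymethoxy)-3,5-bis(3-methylbut-2-en-1-yl)phenyl]prop-2-en-1-one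
Conditions: Me2NCH(OMe)2, toluene, 90 °C
Reagents that add atoms: N,N-dimethylformamide dimethyl acetal, COC(OC)N(C)C
Why: Enaminone condensation of the methyl ketone with the amide acetal should give the E push–pull enaminone, with MOM ethers and prenyl groups inert and the chelated OH not methylated.

**Step 4**
Reactants: 6 cyclohexane-1,3-dione; 7 3-methylbut-2-enal
Product: 8 2,2-dimethyl-2,6,7,8-tetrahydro-5H-chromen-5-one
Conditions: ethylenediammonium diacetate (10 mol %), MeOH, rt to 50 °C
Reagents that add atoms: none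
Why: Knoevenagel condensation of the 1,3-dione with the enal followed by oxa-6π electrocyclization of the 1-oxatriene builds the 2,2-dimethyl-2H-pyran ring.

**Step 5**
Reactants: 8 2,2-dimethyl-2,6,7,8-tetrahydro-5H-chromen-5-one
Product: 11 2,2-dimethyl-2H-chromen-5-ol, via selenide 9 (not isolated), via selenoxide 10 (not isolated)
Conditions: LiN(iPr)2, THF, −78 °C; PhSeCl; then 30% H2O2, pyridine, CH2Cl2, 0 °C to rt
Reagents that add atoms: none
Why: Kinetic α′-deprotonation of the vinylogous ester at C-6, α-selenenylation and selenoxide syn-elimination give a cross-conjugated dienone that tautomerizes to the phenol, and H2O2 does not epoxidize the chromene alkene.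

**Step 6**
Reactants: 11 2,2-dimethyl-2H-chromen-5-ol
Product: 12 2,2-dimethyl-2H-chromene-5,8-dione
Conditions: K2[ON(SO3)2] (2.2 equiv), KH2PO4 buffer, H2O/acetone, 0 °C to rt
Reagents that add atoms: potassium nitrosodisulfonate, [K+].[K+].[O]N(S(=O)(=O)[O-])S(=O)(=O)[O-]
Why: Teuber oxidation: one nitroxyl radical abstracts the phenolic hydrogen and a second delivers oxygen to the free para carbon (C-8), so a para-unsubstituted phenol should give the para-quinone.

**Step 7**
Reactants: 12 2,2-dimethyl-2H-chromene-5,8-dione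
Product: 14 8-diazo-2,2-dimethyl-2H-chromen-5(8H)-one, via tosylhydrazone 13 (not isolated)
Conditions: TsNHNH2 (1.0 equiv), MeOH, 0 °C; then Et3N, CH2Cl2, 0 °C to rt, dark
Reagents that add atoms: p-toluenesulfonohydrazide, Cc1ccc(S(=O)(=O)NN)cc1
Why: Sulfonylhydrazone formation should occur at the more electrophilic C-8 carbonyl (C-5 is a vinylogous ester carbonyl, deactivated by O-1 through C-8a=C-4a), and base-induced loss of sulfinate (Bamford–Stevens-type quinone diazide formation) leaves the diazo group on the future C-1′.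

**Step 8**
Reactants: 5 (E)-3-(dimethylamino)-1-[2-hydroxy-4,6-bis(methoxymethoxy)-3,5-bis(3-methylbut-2-en-1-yl)phenyl]prop-2-en-1-one; 14 8-diazo-2,2-dimethyl-2H-chromen-5(8H)-one
Product: 16 3-(5-hydroxy-2,2-dimethyl-2H-chromen-8-yl)-5,7-bis(methoxymethoxy)-6,8-bis(3-methylbut-2-en-1-yl)-4H-chromen-4-one, via α-aryl enaminone 15 (not isolated)
Conditions: Rh2(OAc)4 (2 mol %), ClCH2CH2Cl, 40 °C, 14 (1.3 equiv) added over 2 h, dark; then AcOH (5 equiv), 60 °C
Reagents that add atoms: none
Why: Proposed new method: divalent rhodium (Rh2(OAc)4) should decompose the para-quinone diazide 14 with loss of N2 to an electrophilic quinoid carbene at C-8 of the chromene (the future C-1′); the α-carbon of the push–pull enaminone 5 (the future C-3) attacks the carbene carbon, rhodium departs as ring B aromatizes to the free 4′-phenolate, and proton transfer gives α-aryl enaminone 15. The closest known reaction types are the rhodium- or gold-catalysed arylation of π-nucleophiles by quinone diazides and the domino α-C–H functionalization/chromone annulation of o-hydroxyaryl enaminones with carbenes from diazo esters or with arenediazonium and diaryliodonium salts. Ring C then closes by intramolecular oxa-Michael addition of the chelated ortho-OH to the aminovinyl β-carbon (6-endo-trig) and β-elimination of Me2NH, the same closure that ends the deoxybenzoin/amide-acetal isoflavone synthesis. No stereocentre is formed. The site on ring B needs no selection because the diazo carbon is the only carbene centre, and the free 4′-OH emerges without a protecting group. Chemoselectivity for C-3 over the prenyl alkenes, the MOM oxygens and the OH rests on the much higher nucleophilicity of the enaminone α-carbon, on chelation of the OH to the carbonyl, and on slow addition of 14, which limits carbene dimerization and capture by released Me2NH.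

**Step 9**
Reactants: 16 3-(5-hydroxy-2,2-dimethyl-2H-chromen-8-yl)-5,7-bis(methoxymethoxy)-6,8-bis(3-methylbut-2-en-1-yl)-4H-chromen-4-one
Product: 17 Kanzonol L
Conditions: 3 M aq HCl, MeOH, 40 °C
Reagents that add atoms: none
Why: Acid-catalysed acetal methanolysis should free the 5- and 7-OH groups; mild temperature and short time are chosen because stronger acid would cyclize a prenyl group onto a neighbouring OH.

**Compound list**

1 | 2,4,6-trihydroxyacetophenone | CC(=O)c1c(O)cc(O)cc1O | starting material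
2 | 1-bromo-3-methylbut-2-ene (prenyl bromide) | CC(C)=CCBr | starting material
3 | 1-[2,4,6-trihydroxy-3,5-bis(3-methylbut-2-en-1-yl)phenyl]ethan-1-one | CC(=O)c1c(O)c(CC=C(C)C)c(O)c(CC=C(C)C)c1O | intermediate
4 | 1-[2-hydroxy-4,6-bis(methoxymethoxy)-3,5-bis(3-methylbut-2-en-1-yl)phenyl]ethan-1-one | CC(=O)c1c(O)c(CC=C(C)C)c(OCOC)c(CC=C(C)C)c1OCOC | intermediate
5 | (E)-3-(dimethylamino)-1-[2-hydroxy-4,6-bis(methoxymethoxy)-3,5-bis(3-methylbut-2-en-1-yl)phenyl]prop-2-en-1-one | CN(C)/C=C/C(=O)c1c(O)c(CC=C(C)C)c(OCOC)c(CC=C(C)C)c1OCOC | intermediate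
6 | cyclohexane-1,3-dione | O=C1CCCC(=O)C1 | starting material
7 | 3-methylbut-2-enal | CC(C)=CC=O | starting material
8 | 2,2-dimethyl-2,6,7,8-tetrahydro-5H-chromen-5-one | CC1(C)C=CC2=C(O1)CCCC2=O | intermediate
9 | 2,2-dimethyl-6-(phenylselanyl)-2,6,7,8-tetrahydro-5H-chromen-5-one (racemic) | CC1(C)C=CC2=C(O1)CCC([Se]c3ccccc3)C2=O | intermediate (not isolated)
10 | 2,2-dimethyl-6-(phenylseleninyl)-2,6,7,8-tetrahydro-5H-chromen-5-one (mixture of stereoisomers) | CC1(C)C=CC2=C(O1)CCC([Se](=O)c3ccccc3)C2=O | intermediate (not isolated)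
11 | 2,2-dimethyl-2H-chromen-5-ol | CC1(C)C=Cc2c(O)cccc2O1 | intermediate
12 | 2,2-dimethyl-2H-chromene-5,8-dione | CC1(C)C=CC2=C(O1)C(=O)C=CC2=O | intermediate
13 | N′-[2,2-dimethyl-5-oxo-2H-chromen-8(5H)-ylidene]-4-methylbenzenesulfonohydrazide (C=N geometry not controlled) | CC1(C)C=CC2=C(O1)C(=NNS(=O)(=O)c3ccc(C)cc3)C=CC2=O | intermediate (not isolated)
14 | 8-diazo-2,2-dimethyl-2H-chromen-5(8H)-one (para-quinone diazide; zwitterion 5-oxido-2,2-dimethyl-2H-chromene-8-diazonium) | CC1(C)C=CC2=C(O1)C(=[N+]=[N-])C=CC2=O | intermediate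
15 | 3-(dimethylamino)-2-(5-hydroxy-2,2-dimethyl-2H-chromen-8-yl)-1-[2-hydroxy-4,6-bis(methoxymethoxy)-3,5-bis(3-methylbut-2-en-1-yl)phenyl]prop-2-en-1-one (drawn E; geometry not controlled) | CN(C)/C=C(\c1ccc(O)c2c1OC(C)(C)C=C2)C(=O)c1c(O)c(CC=C(C)C)c(OCOC)c(CC=C(C)C)c1OCOC | intermediate (not isolated)
16 | 3-(5-hydroxy-2,2-dimethyl-2H-chromen-8-yl)-5,7-bis(methoxymethoxy)-6,8-bis(3-methylbut-2-en-1-yl)-4H-chromen-4-one | COCOc1c(CC=C(C)C)c(OCOC)c2c(=O)c(-c3ccc(O)c4c3OC(C)(C)C=C4)coc2c1CC=C(C)C | intermediate
17 | Kanzonol L, 5,7-dihydroxy-3-(5-hydroxy-2,2-dimethyl-2H-chromen-8-yl)-6,8-bis(3-methylbut-2-en-1-yl)-4H-chromen-4-one | CC(C)=CCc1c(O)c(CC=C(C)C)c2occ(-c3ccc(O)c4c3OC(C)(C)C=C4)c(=O)c2c1O | target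

**Totals**

Total step count: 9. Longest linear sequence: 6 steps (steps 4 to 9, from cyclohexane-1,3-dione); the ring A branch is 5 steps (steps 1 to 3, then 8 and 9).

**Steps most likely to fail**

Step 8 (new method). The carbene may be lost to dimerization, to N–H insertion into the dimethylamine released on ring closure, or to cyclopropanation of a prenyl alkene, and the diazide may azo-couple to the enaminone before it loses nitrogen. The fallback uses known chemistry, sets out from 5 and 14 and comes back at 16. Iodocyclization of 5 with I2 and pyridine in CHCl3 at 0 °C should give 3-iodo-5,7-bis(methoxymethoxy)-6,8-bis(3-methylbut-2-en-1-yl)-4H-chromen-4-one F1. Acidification of 14 (aq H2SO4, 0 °C) to the 4-hydroxyarenediazonium ion and treatment with KI (Sandmeyer-type iododediazoniation) should give 8-iodo-2,2-dimethyl-2H-chromen-5-ol F2. Miyaura borylation of F2 (B2pin2, PdCl2(dppf), KOAc, dioxane, 80 °C) should give 2,2-dimethyl-8-(4,4,5,5-tetramethyl-1,3,2-dioxaborolan-2-yl)-2H-chromen-5-ol F3. Suzuki–Miyaura coupling of F1 with F3 (Pd(PPh3)4, Na2CO3, DME/H2O, 80 °C) should then give 16.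

Step 7. Condensation at the wrong carbonyl (C-5), conjugate addition of the hydrazide at C-6/C-7 or reduction of the quinone to the hydroquinone may compete. The fallback sets out from 11 and comes back at 14, bypassing 12. Azo coupling of the phenolate of 11 with benzenediazonium chloride (PhNH2, NaNO2, HCl; then aq NaOH, 0 °C) is para-selective for a phenolate and should give (E)-2,2-dimethyl-8-(phenyldiazenyl)-2H-chromen-5-ol F4. Reductive cleavage with Na2S2O4 (aq EtOH, 60 °C) should give 8-amino-2,2-dimethyl-2H-chromen-5-ol F5. Diazotization (isoamyl nitrite, HCl, EtOH, 0 °C) and neutralization with K2CO3 should give 14.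

Step 9. Acid may cyclize a prenyl group onto the neighbouring phenol (chroman formation) or add solvent to the prenyl or chromene alkenes before both acetals are gone. The fallback replaces the acid-labile protection by allyl ethers that leave under neutral conditions; it sets out from 3 and comes back at 17. Allyl bromide and K2CO3 in acetone should give 1-[2-hydroxy-4,6-bis(allyloxy)-3,5-bis(3-methylbut-2-en-1-yl)phenyl]ethan-1-one F6. Condensation as in step 3 should give the corresponding enaminone, (E)-1-[4,6-bis(allyloxy)-2-hydroxy-3,5-bis(3-methylbut-2-en-1-yl)phenyl]-3-(dimethylamino)prop-2-en-1-one F7. The conditions of step 8 with 14 should carry F7 through the non-isolated 2-(5-hydroxy-2,2-dimethyl-2H-chromen-8-yl) enaminone F8 to 5,7-bis(allyloxy)-3-(5-hydroxy-2,2-dimethyl-2H-chromen-8-yl)-6,8-bis(3-methylbut-2-en-1-yl)-4H-chromen-4-one F9. Deallylation with zerovalent palladium (Pd(PPh3)4, K2CO3, MeOH, rt), which leaves C-prenyl groups untouched, should give 17.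

**Further compounds**

F1 | step 8 | 3-iodo-5,7-bis(methoxymethoxy)-6,8-bis(3-methylbut-2-en-1-yl)-4H-chromen-4-one | COCOc1c(CC=C(C)C)c(OCOC)c2c(=O)c(I)coc2c1CC=C(C)C
F2 | step 8 | 8-iodo-2,2-dimethyl-2H-chromen-5-ol | CC1(C)C=Cc2c(O)ccc(I)c2O1
F3 | step 8 | 2,2-dimethyl-8-(4,4,5,5-tetramethyl-1,3,2-dioxaborolan-2-yl)-2H-chromen-5-ol | CC1(C)C=Cc2c(O)ccc(B3OC(C)(C)C(C)(C)O3)c2O1
F4 | step 7 | (E)-2,2-dimethyl-8-(phenyldiazenyl)-2H-chromen-5-ol | CC1(C)C=Cc2c(O)ccc(/N=N/c3ccccc3)c2O1
F5 | step 7 | 8-amino-2,2-dimethyl-2H-chromen-5-ol | CC1(C)C=Cc2c(O)ccc(N)c2O1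
F6 | step 9 | 1-[2-hydroxy-4,6-bis(allyloxy)-3,5-bis(3-methylbut-2-en-1-yl)phenyl]ethan-1-one | CC(=O)c1c(O)c(CC=C(C)C)c(OCC=C)c(CC=C(C)C)c1OCC=C
F7 | step 9 | (E)-1-[4,6-bis(allyloxy)-2-hydroxy-3,5-bis(3-methylbut-2-en-1-yl)phenyl]-3-(dimethylamino)prop-2-en-1-one | CN(C)/C=C/C(=O)c1c(O)c(CC=C(C)C)c(OCC=C)c(CC=C(C)C)c1OCC=C
F8 | step 9 | 1-[4,6-bis(allyloxy)-2-hydroxy-3,5-bis(3-methylbut-2-en-1-yl)phenyl]-3-(dimethylamino)-2-(5-hydroxy-2,2-dimethyl-2H-chromen-8-yl)prop-2-en-1-one (drawn E; not isolated) | CN(C)/C=C(\c1ccc(O)c2c1OC(C)(C)C=C2)C(=O)c1c(O)c(CC=C(C)C)c(OCC=C)c(CC=C(C)C)c1OCC=C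
F9 | step 9 | 5,7-bis(allyloxy)-3-(5-hydroxy-2,2-dimethyl-2H-chromen-8-yl)-6,8-bis(3-methylbut-2-en-1-yl)-4H-chromen-4-one | C=CCOc1c(CC=C(C)C)c(OCC=C)c2c(=O)c(-c3ccc(O)c4c3OC(C)(C)C=C4)coc2c1CC=C(C)C
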